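## Structural features

The target 17 is a flavanone: benzo ring A (C4a, C5–C8, C8a) is fused to dihydropyranone ring C (O1, C2, C3, C4), with a 4-hydroxyphenyl ring B on C2 and an N-methylpiperidine ring D (N1'', C2''–C6'') joined through C2'' to C6. C6 lies between the 5-OH and 7-OH groups and para to O1, so ring A is a fully differentiated phloroglucinol whose only free position is C8. The two stereocentres, C2 (S) and C2'' (R), are six bonds apart across ring A and cannot control each other. C2 is a benzylic ether β to the C4 ketone and epimerises under base by retro-oxa-Michael opening to the 2'-hydroxychalcone. C2'' is a benzylic amine ortho to two phenols and para to O1, so its ammonium/phenoxide form can ionise to a quinone methide (retro-Mannich), and the free phloroglucinol ring is oxidation-prone. The real difficulty is threefold: carbon substitution at C6 and not at the equally activated C8, a configurationally fragile C2'' on a ring-A carbon flanked by two oxygens, and independent reagent control of two unrelated centres.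

The key step exploits the fact that ring D is the hexahydro form of a 1-methylpyridinium ring whose only stereocentre is C2''. At the aromatic oxidation level the C6–C2'' bond is a biaryl bond, ring D is flat, achiral and inert to the phenoxide stages, and C2'' can be created last by asymmetric hydrogenation. A second feature gives the regiocontrol: C6 is para to O1, so a phenol that carries the future ring D para to its OH has two equivalent ortho positions, and annulation of ring C can give only the C6 isomer.

## Logic of the disconnections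

17 ⇒ 16. Cut: the three O–CH2Ph bonds at O5, O7 and O4'. The free phenols cause both the oxidative and the quinone-methide lability, so they are carried as benzyl ethers that come off under neutral hydrogenolysis. Gain: every earlier intermediate is non-phenolic at O5 and O7. Demand: the hydrogenolysis must stop short of the benzylic C2–O1 and C2''–N bonds and of the C4 carbonyl.

16 ⇒ 15 (key). Cut: the six C–H bonds at C2''–C6'' made when three H2 add to ring D; in the reverse sense ring D of 16 becomes the 1-methylpyridinium ring of 15. Reason: C2'' is the most fragile centre and is best made after O1 is locked in ring C and after all phenoxide chemistry is over. Gain: one stereocentre and one basic amine fewer, a flat achiral substituent at C6, and a C6–C2'' bond that is now open to sp2–sp2 cross-coupling. Demand: one face of C2'' must be selected by the catalyst, and the ketone, the benzyl ethers and C2 must be left alone. In one sentence, the route is the asymmetric hydrogenation of the pyridinium ring of 15.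

15 ⇒ 13 + 14. Cut: C2–C1'. Reason: C2 is set by enantioselective conjugate arylation of a flat chromone and not by an uncontrolled phenol-to-enone ring closure, and ring B arrives as a commercial boronic acid. Gain: ring C of 13 has no stereocentre. Demand: face selection at C2 by the chiral palladium catalyst, on an acceptor that must not bind palladium through nitrogen; hence the N-methyl cation is in place first.

13 ⇒ 12. Cut: N1''–CH3. Reason: the methyl group is added by simple alkylation, which also supplies the activation needed for the key step. Gain: a neutral, chromatographable biaryl. Demand: alkylation at nitrogen and not at the pyranone carbonyl oxygen.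

12 ⇒ 10 ⇒ 8 + 9. Cut: O1–C2 (oxa-Michael closure of ring C through 11) and C4–C3 (acetylide addition). Reason: ring C is assembled from the phenol oxygen, an ortho formyl group and the two carbons of 9 under non-acidic conditions that spare the benzyl ethers. Gain: a simple salicylaldehyde. Demand: oxidation of the carbinol without attack on the electron-rich phenol, and closure in the 6-endo sense.

8 ⇒ 7. Cut: C4a–C4 (the formyl carbon). Reason: in 7 the hydroxyl (the future O1) is para to the pyridyl group and its two ortho positions are equivalent, so ortho-formylation can only give the pattern that leads to C6 substitution. Gain: the C6/C8 problem is removed by symmetry and not by selectivity. Demand: ortho-specific monoformylation.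

7 ⇒ 6 ⇒ 2 + 3. Cut: O–Si, then the C6–C2'' biaryl bond. Reason: the carbon between the two benzyloxy groups of 2 is the unique site for directed metalation (through 4 and 5), and 3 is a good electrophile for Negishi coupling. Gain: two commercial aromatics. Demand: metalation between the benzyloxy groups and not next to the silyl ether, and coupling of a di-ortho-substituted arylzinc.

2 ⇒ 1. Cut: O–Si. Reason: the silyl ether marks the oxygen that becomes O1 and blocks its ortho positions during metalation. Demand: none beyond routine silylation.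

## Other disconnections considered

Alternative 1: (the first that comes to mind) Cut C6–C2'' in the biogenetic sense. The forward key step is a Mannich-type (aza-Friedel–Crafts) addition of (2S)-naringenin A1 to the cyclic iminium salt A2. C6 and C8 of A1 are both ortho/para to three oxygens, so the 8-substituted isomer A3 is expected beside 17. A2 is flat and unbiased, so C2'' would form without face control. The adduct stays in retro-Mannich equilibrium, and the conditions that generate A2 (base or warm acid) are those that open ring C. It is one step, but it decides neither the regiochemistry nor either stereocentre.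

Alternative 2: Cut the same C6–C2'' bond with reversed polarity at C2''. The forward key step is a stereoretentive Negishi sp3–sp2 coupling of the α-amino organozinc A4 with the aryl bromide A5 to give the N-Boc-2-arylpiperidine A6, followed by reduction of the carbamate to N-methyl. A5 is electron-rich and di-ortho-substituted, the worst case for oxidative addition and for reductive elimination of a secondary alkyl group, where β-hydride elimination competes. The configurational integrity of A4 is limited. The carbamate reduction needs a hydride reagent, which forces C2'' to be set before the ketone exists; C2'' would then have to survive the phenoxide stages. The chosen plan makes the same bond as an sp2–sp2 coupling and postpones C2''.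

Alternative 3: Cut N1''–C2'' by a single-atom ring expansion. The forward key step is a Beckmann rearrangement of the oxime A8 of the (2R)-2-arylcyclopentanone A7, in which the aryl-bearing carbon migrates with retention to give the lactam A9; lactam reduction and N-methylation would complete ring D. A7 carries an enolisable benzylic α-hydrogen, so the centre is at risk before it migrates, and a single oxime geometry is required. Making A7 enantioselectively and then reducing and methylating A9 costs at least five more steps than hydrogenating a pyridinium, and the hydride reduction again rules out a late timing.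

Key step: step 9

Assumption: 1, 3, 9 (as its THF solution) and 14 are taken as commercial, and the hindered C6–C2'' axis of 13 and 15 is taken as giving no separable atropisomers (it ceases to be a biaryl axis in step 9).

## Steps

Step 1
Reactants: 1 3,5-bis(benzyloxy)phenol
Product: 2 [3,5-bis(benzyloxy)phenoxy]tri(propan-2-yl)silane
Conditions: TIPSCl (1.2 equiv), imidazole (2 equiv), DMF, rt
Reagents that add atoms: chlorotri(propan-2-yl)silane (TIPSCl), CC(C)[Si](Cl)(C(C)C)C(C)C
Why: Imidazole-promoted silylation of a phenol; the bulky, non-coordinating silyl ether marks the oxygen that becomes O1 and blocks its ortho positions against metalation in step 2.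

Step 2
Reactants: 2 [3,5-bis(benzyloxy)phenoxy]tri(propan-2-yl)silane; 3 2-bromopyridine
Product: 6 2-{2,6-bis(benzyloxy)-4-[tri(propan-2-yl)silyloxy]phenyl}pyridine, via aryllithium 4 (not isolated), via arylzinc chloride 5 (not isolated)
Conditions: n-BuLi (1.1 equiv), THF, 0 °C; ZnCl2 (1.2 equiv), 0 °C to rt; 3, Pd2(dba)3 (2 mol%), SPhos (8 mol%), 65 °C
Reagents that add atoms: none
Why: Directed ortho-metalation should occur at the one C–H flanked by two alkoxy groups (cooperative coordination of lithium; the silyloxy group neither coordinates nor leaves room beside it). Transmetalation to zinc and Negishi coupling with the electron-poor 2-halopyridine then form the future C6–C2'' bond as a biaryl bond; a dialkylbiarylphosphine is chosen because the arylzinc is di-ortho-substituted.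

Step 3
Reactants: 6 2-{2,6-bis(benzyloxy)-4-[tri(propan-2-yl)silyloxy]phenyl}pyridine
Product: 7 3,5-bis(benzyloxy)-4-(pyridin-2-yl)phenol
Conditions: TBAF (1.1 equiv), AcOH (1.1 equiv), THF, 0 °C
Reagents that add atoms: none
Why: Fluoride cleavage of an aryl silyl ether, buffered with acetic acid; it frees the single phenol that becomes O1, para to the pyridyl group.

Step 4
Reactants: 7 3,5-bis(benzyloxy)-4-(pyridin-2-yl)phenol
Product: 8 4,6-bis(benzyloxy)-2-hydroxy-5-(pyridin-2-yl)benzaldehyde
Conditions: MgCl2 (2 equiv), Et3N (4 equiv), (CH2O)n (6 equiv), MeCN, 80 °C; then 1 M HCl to pH 5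
Reagents that add atoms: paraformaldehyde (as formaldehyde), C=O
Why: Magnesium phenoxide-directed ortho-formylation (formaldehyde adds within the magnesium chelate, then hydride passes to a second formaldehyde) is ortho-specific and tolerates benzyl ethers and the free pyridine. The two ortho positions of 7 are equivalent, so a single aldehyde should result, and the C6 versus C8 question is settled here by symmetry.

Step 5
Reactants: 8 4,6-bis(benzyloxy)-2-hydroxy-5-(pyridin-2-yl)benzaldehyde; 9 ethynylmagnesium bromide
Product: 10 1-[4,6-bis(benzyloxy)-2-hydroxy-5-(pyridin-2-yl)phenyl]prop-2-yn-1-ol (racemic)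
Conditions: 9 (0.5 M in THF, 3 equiv), THF, 0 °C to rt; sat. aq. NH4Cl; crude product used directly
Reagents that add atoms: none
Why: 1,2-Addition of an alkynyl Grignard reagent to the aldehyde; the first equivalent is consumed by the phenol. The new carbinol centre is racemic and is removed in step 6.

Step 6
Reactants: 10 1-[4,6-bis(benzyloxy)-2-hydroxy-5-(pyridin-2-yl)phenyl]prop-2-yn-1-ol
Product: 12 5,7-bis(benzyloxy)-6-(pyridin-2-yl)-4H-chromen-4-one, via ynone 11 (not isolated)
Conditions: MnO2 (15 equiv), CH2Cl2, rt; filter; K2CO3 (0.2 equiv), acetone, rt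
Reagents that add atoms: none
Why: MnO2 oxidises the benzylic-propargylic carbinol under neutral conditions. The ortho-hydroxyaryl ynone then closes ring C by base-catalysed intramolecular oxa-Michael addition at the alkyne terminus (6-endo-dig, the electronically favoured conjugate mode), giving the chromone.

Step 7
Reactants: 12 5,7-bis(benzyloxy)-6-(pyridin-2-yl)-4H-chromen-4-one
Product: 13 2-[5,7-bis(benzyloxy)-4-oxo-4H-chromen-6-yl]-1-methylpyridin-1-ium trifluoromethanesulfonate
Conditions: MeOTf (1.05 equiv), CH2Cl2, 0 °C
Reagents that add atoms: methyl trifluoromethanesulfonate (MeOTf), COS(=O)(=O)C(F)(F)F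
Why: Menshutkin N-alkylation of the pyridine, the most nucleophilic site; one equivalent at 0 °C should leave the far less nucleophilic pyranone carbonyl oxygen alone. The cation activates ring D for step 9 and removes a palladium-binding nitrogen before step 8.

Step 8
Reactants: 13 2-[5,7-bis(benzyloxy)-4-oxo-4H-chromen-6-yl]-1-methylpyridin-1-ium trifluoromethanesulfonate; 14 [4-(benzyloxy)phenyl]boronic acid
Product: 15 2-{(2S)-5,7-bis(benzyloxy)-2-[4-(benzyloxy)phenyl]-4-oxo-3,4-dihydro-2H-chromen-6-yl}-1-methylpyridin-1-ium trifluoromethanesulfonate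
Conditions: Pd(OCOCF3)2 (10 mol%), (R)-t-BuPyOx (12 mol%), NH4PF6 (30 mol%), H2O (5 equiv), ClCH2CH2Cl, 60 °C
Reagents that add atoms: none
Why: Asymmetric conjugate addition of an arylboronic acid to a chromone, catalysed by divalent palladium with a chiral pyridine-oxazoline ligand (transmetalation, enantiodetermining carbopalladation of C2=C3, protonolysis of the palladium enolate). The aryl group must add to the Re face of C2 (O1 > C3 > H) to give 2S; the (R)-ligand is chosen by analogy with the facial sense of this catalyst class on cyclic enones, and its antipode is used if the sense proves opposite. The mildly acidic medium gives no path for retro-oxa-Michael opening of the product.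

Step 9
Reactants: 15 2-{(2S)-5,7-bis(benzyloxy)-2-[4-(benzyloxy)phenyl]-4-oxo-3,4-dihydro-2H-chromen-6-yl}-1-methylpyridin-1-ium trifluoromethanesulfonate
Product: 16 (2S)-5,7-bis(benzyloxy)-2-[4-(benzyloxy)phenyl]-6-[(2R)-1-methylpiperidin-2-yl]-2,3-dihydro-4H-chromen-4-one
Conditions: [Ir(cod)Cl]2 (2 mol%), SynPhos (4.4 mol%, enantiomer chosen for the R configuration at C2''), Bu4NI (10 mol%), H2 (40 bar), toluene/CH2Cl2 1:1, 30 °C; then aq. NaHCO3
Reagents that add atoms: none
Why: The reaction is the iridium-catalysed asymmetric hydrogenation of a 2-aryl-N-alkylpyridinium salt, a known reaction type applied here to a hindered member of the class. The cationic ring is the only unit of 15 that accepts hydride from the iridium hydride formed by heterolysis of H2: 1,4-addition gives a dihydropyridine, enamine protonation and a second hydride transfer give the 2-aryl-1-methyl-tetrahydropyridine, and protonation at C3'' gives the cyclic iminium whose reduction at C2'' is stereodetermining. No ring is closed; ring D is saturated in place. C2'' is the only new stereocentre and is set by the chiral diphosphine, which must deliver hydride to the Si face of C2'' (N1'' > C6 > C3'') to give R; the ligand enantiomer is chosen so that this face reacts. The resident C2 centre is six bonds away and gives no useful bias, so the step is catalyst-controlled, and any minor C2'' epimer is a diastereomer of 16 that can be removed. Chemoselectivity over the C4 ketone, three benzyl ethers and the benzenoid rings is secured by the positive charge, which makes the pyridinium far more hydride-accepting than the donor-substituted aryl ketone. The medium stays acidic (the released HOTf is held by the product amine), so base-triggered epimerisation of C2 has no entry, and C2'' appears only after O1 is locked in ring C. The main uncertainty is the twisted di-ortho-alkoxy aryl group on C2'', which may slow hydride delivery and lower face discrimination.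

Step 10
Reactants: 16 (2S)-5,7-bis(benzyloxy)-2-[4-(benzyloxy)phenyl]-6-[(2R)-1-methylpiperidin-2-yl]-2,3-dihydro-4H-chromen-4-one
Product: 17 (2S)-5,7-dihydroxy-2-(4-hydroxyphenyl)-6-[(2R)-1-methylpiperidin-2-yl]-2,3-dihydro-4H-chromen-4-one
Conditions: H2 (1 atm), 10% Pd/C, EtOAc/MeOH 1:1, rt
Reagents that add atoms: none
Why: Heterogeneous hydrogenolysis of three aryl benzyl ethers under neutral conditions; these should cleave faster than the hindered benzylic C2''–N and C2–O1 bonds. Neither stereocentre is exposed to base or heat.

## Compound list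

1 | 3,5-bis(benzyloxy)phenol | Oc1cc(OCc2ccccc2)cc(OCc2ccccc2)c1 | starting material
2 | [3,5-bis(benzyloxy)phenoxy]tri(propan-2-yl)silane | CC(C)[Si](Oc1cc(OCc2ccccc2)cc(OCc2ccccc2)c1)(C(C)C)C(C)C | intermediate
3 | 2-bromopyridine | Brc1ccccn1 | starting material
4 | {2,6-bis(benzyloxy)-4-[tri(propan-2-yl)silyloxy]phenyl}lithium | [Li]c1c(OCc2ccccc2)cc(O[Si](C(C)C)(C(C)C)C(C)C)cc1OCc1ccccc1 | intermediate
5 | chloro{2,6-bis(benzyloxy)-4-[tri(propan-2-yl)silyloxy]phenyl}zinc | Cl[Zn]c1c(OCc2ccccc2)cc(O[Si](C(C)C)(C(C)C)C(C)C)cc1OCc1ccccc1 | intermediate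
6 | 2-{2,6-bis(benzyloxy)-4-[tri(propan-2-yl)silyloxy]phenyl}pyridine | CC(C)[Si](Oc1cc(OCc2ccccc2)c(-c2ccccn2)c(OCc2ccccc2)c1)(C(C)C)C(C)C | intermediate
7 | 3,5-bis(benzyloxy)-4-(pyridin-2-yl)phenol | Oc1cc(OCc2ccccc2)c(-c2ccccn2)c(OCc2ccccc2)c1 | intermediate
8 | 4,6-bis(benzyloxy)-2-hydroxy-5-(pyridin-2-yl)benzaldehyde | O=Cc1c(O)cc(OCc2ccccc2)c(-c2ccccn2)c1OCc1ccccc1 | intermediate
9 | ethynylmagnesium bromide | C#C[Mg]Br | starting material
10 | 1-[4,6-bis(benzyloxy)-2-hydroxy-5-(pyridin-2-yl)phenyl]prop-2-yn-1-ol (racemic) | C#CC(O)c1c(O)cc(OCc2ccccc2)c(-c2ccccn2)c1OCc1ccccc1 | intermediate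
11 | 1-[4,6-bis(benzyloxy)-2-hydroxy-5-(pyridin-2-yl)phenyl]prop-2-yn-1-one | C#CC(=O)c1c(O)cc(OCc2ccccc2)c(-c2ccccn2)c1OCc1ccccc1 | intermediate
12 | 5,7-bis(benzyloxy)-6-(pyridin-2-yl)-4H-chromen-4-one | O=c1ccoc2cc(OCc3ccccc3)c(-c3ccccn3)c(OCc3ccccc3)c12 | intermediate
13 | 2-[5,7-bis(benzyloxy)-4-oxo-4H-chromen-6-yl]-1-methylpyridin-1-ium trifluoromethanesulfonate | C[n+]1ccccc1-c1c(OCc2ccccc2)cc2occc(=O)c2c1OCc1ccccc1.[O-]S(=O)(=O)C(F)(F)F | intermediate
14 | [4-(benzyloxy)phenyl]boronic acid | OB(O)c1ccc(OCc2ccccc2)cc1 | starting material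
15 | 2-{(2S)-5,7-bis(benzyloxy)-2-[4-(benzyloxy)phenyl]-4-oxo-3,4-dihydro-2H-chromen-6-yl}-1-methylpyridin-1-ium trifluoromethanesulfonate | C[n+]1ccccc1-c1c(OCc2ccccc2)cc2c(c1OCc1ccccc1)C(=O)C[C@@H](c1ccc(OCc3ccccc3)cc1)O2.[O-]S(=O)(=O)C(F)(F)F | intermediate
16 | (2S)-5,7-bis(benzyloxy)-2-[4-(benzyloxy)phenyl]-6-[(2R)-1-methylpiperidin-2-yl]-2,3-dihydro-4H-chromen-4-one | CN1CCCC[C@@H]1c1c(OCc2ccccc2)cc2c(c1OCc1ccccc1)C(=O)C[C@@H](c1ccc(OCc3ccccc3)cc1)O2 | intermediate
17 | (2S)-5,7-dihydroxy-2-(4-hydroxyphenyl)-6-[(2R)-1-methylpiperidin-2-yl]-2,3-dihydro-4H-chromen-4-one | CN1CCCC[C@@H]1c1c(O)cc2c(c1O)C(=O)C[C@@H](c1ccc(O)cc1)O2 | target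

## Step count and least certain steps

Total step count: 10. Longest linear sequence: 10 (the route is linear; 3, 9 and 14 enter as commercial reagents).

Step 9 (key step). Most likely failure: stalling at the enamine stage or poor facial selectivity at the hindered C2'' iminium, because the di-ortho-alkoxy aryl group is twisted and shields both faces; reduction of the C4 carbonyl at long reaction times is a second risk. Fallback (sets out from 2, returns at 16): C2'' is set early by auxiliary control and not by hydrogenation. Lithiation of 2 as in step 2 and quenching of 4 with DMF would give 2,6-bis(benzyloxy)-4-[tri(propan-2-yl)silyloxy]benzaldehyde F1. Condensation with (S)-2-methylpropane-2-sulfinamide (Ti(OEt)4, THF) would give (S)-N-[(E)-{2,6-bis(benzyloxy)-4-[tri(propan-2-yl)silyloxy]phenyl}methylidene]-2-methylpropane-2-sulfinamide F2. Addition of 4-chlorobutylmagnesium bromide in CH2Cl2 through the chelated six-membered transition state should give (S)-N-[(1R)-1-{2,6-bis(benzyloxy)-4-[tri(propan-2-yl)silyloxy]phenyl}-5-chloropentyl]-2-methylpropane-2-sulfinamide F3. Removal of the auxiliary (HCl, MeOH), ring closure by N-alkylation (K2CO3, NaI, MeCN) and reductive methylation (HCHO, NaBH(OAc)3), run without isolation, would give (2R)-2-{2,6-bis(benzyloxy)-4-[tri(propan-2-yl)silyloxy]phenyl}-1-methylpiperidine F4. The conditions of steps 3 to 6 are then applied to this series: 3,5-bis(benzyloxy)-4-[(2R)-1-methylpiperidin-2-yl]phenol F5, 4,6-bis(benzyloxy)-2-hydroxy-5-[(2R)-1-methylpiperidin-2-yl]benzaldehyde F6, 1-{4,6-bis(benzyloxy)-2-hydroxy-5-[(2R)-1-methylpiperidin-2-yl]phenyl}prop-2-yn-1-ol F7 (carbinol epimers, oxidised with a periodinane in place of MnO2 to spare the N-methyl group) and 5,7-bis(benzyloxy)-6-[(2R)-1-methylpiperidin-2-yl]-4H-chromen-4-one F8. Step 8 on the triflic acid salt of F8 with 14 then gives 16. This route exposes C2'' to the phenoxide stages, which is why it is held in reserve.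

Step 8. Most likely failure: low conversion or eroded enantioselectivity, because the electron-rich boronic acid is prone to protodeboronation and a cationic chromone is an untried acceptor for this catalyst. Fallback (sets out from 13, returns at 16): catalyst control at C2 is given up in favour of diastereomer separation. The addition is run with an achiral ligand (2,2'-bipyridine) to give 2-{(2RS)-5,7-bis(benzyloxy)-2-[4-(benzyloxy)phenyl]-4-oxo-3,4-dihydro-2H-chromen-6-yl}-1-methylpyridin-1-ium trifluoromethanesulfonate F9. Step 9 then gives 16 together with (2R)-5,7-bis(benzyloxy)-2-[4-(benzyloxy)phenyl]-6-[(2R)-1-methylpiperidin-2-yl]-2,3-dihydro-4H-chromen-4-one F10. These are diastereomers and can be separated by chromatography or crystallisation. F10 is re-equilibrated at C2 by amine-catalysed ring opening and reclosure (retro-oxa-Michael/oxa-Michael, which does not touch C2'') and separated again.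

Step 6. Most likely failure: oxidation of the electron-rich phenol ring in competition with the carbinol, or ionisation of the ortho-hydroxybenzylic carbinol before it is oxidised. Fallback (sets out from 7, returns at 12, replacing steps 4 to 6): ring C is closed at C4–C4a by acylation and not at O1–C2. Oxa-Michael addition of 7 to tert-butyl propiolate (DABCO cat., CH2Cl2) would give tert-butyl (2E)-3-[3,5-bis(benzyloxy)-4-(pyridin-2-yl)phenoxy]prop-2-enoate F11. TFA would give (2E)-3-[3,5-bis(benzyloxy)-4-(pyridin-2-yl)phenoxy]prop-2-enoic acid F12. Intramolecular Friedel–Crafts acylation (TFAA, or P2O5 in MeSO3H) at either of the two equivalent ortho positions then gives 12.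

Step 10. Most likely failure: over-reduction, that is hydrogenolysis of the benzylic C2–O1 or C2''–N bond or reduction of the C4 carbonyl before the third benzyl ether is gone. Fallback (sets out from 16, returns at 17): the ethers are cleaved by Lewis acid and not by hydrogen, with BCl3 and pentamethylbenzene as cation scavenger in CH2Cl2 at −78 °C, followed by a methanol quench. No new intermediate is involved.

## Further compounds

F1 | step 9 | 2,6-bis(benzyloxy)-4-[tri(propan-2-yl)silyloxy]benzaldehyde | O=Cc1c(OCc2ccccc2)cc(O[Si](C(C)C)(C(C)C)C(C)C)cc1OCc1ccccc1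
F2 | step 9 | (S)-N-[(E)-{2,6-bis(benzyloxy)-4-[tri(propan-2-yl)silyloxy]phenyl}methylidene]-2-methylpropane-2-sulfinamide | CC(C)(C)[S@](=O)/N=C/c1c(OCc2ccccc2)cc(O[Si](C(C)C)(C(C)C)C(C)C)cc1OCc1ccccc1
F3 | step 9 | (S)-N-[(1R)-1-{2,6-bis(benzyloxy)-4-[tri(propan-2-yl)silyloxy]phenyl}-5-chloropentyl]-2-methylpropane-2-sulfinamide | CC(C)(C)[S@](=O)N[C@H](CCCCCl)c1c(OCc2ccccc2)cc(O[Si](C(C)C)(C(C)C)C(C)C)cc1OCc1ccccc1
F4 | step 9 | (2R)-2-{2,6-bis(benzyloxy)-4-[tri(propan-2-yl)silyloxy]phenyl}-1-methylpiperidine | CN1CCCC[C@@H]1c1c(OCc2ccccc2)cc(O[Si](C(C)C)(C(C)C)C(C)C)cc1OCc1ccccc1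
F5 | step 9 | 3,5-bis(benzyloxy)-4-[(2R)-1-methylpiperidin-2-yl]phenol | CN1CCCC[C@@H]1c1c(OCc2ccccc2)cc(O)cc1OCc1ccccc1
F6 | step 9 | 4,6-bis(benzyloxy)-2-hydroxy-5-[(2R)-1-methylpiperidin-2-yl]benzaldehyde | CN1CCCC[C@@H]1c1c(OCc2ccccc2)cc(O)c(C=O)c1OCc1ccccc1
F7 | step 9 | 1-{4,6-bis(benzyloxy)-2-hydroxy-5-[(2R)-1-methylpiperidin-2-yl]phenyl}prop-2-yn-1-ol (carbinol epimers) | CN1CCCC[C@@H]1c1c(OCc2ccccc2)cc(O)c(C(O)C#C)c1OCc1ccccc1
F8 | step 9 | 5,7-bis(benzyloxy)-6-[(2R)-1-methylpiperidin-2-yl]-4H-chromen-4-one | CN1CCCC[C@@H]1c1c(OCc2ccccc2)cc2occc(=O)c2c1OCc1ccccc1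
F9 | step 8 | 2-{(2RS)-5,7-bis(benzyloxy)-2-[4-(benzyloxy)phenyl]-4-oxo-3,4-dihydro-2H-chromen-6-yl}-1-methylpyridin-1-ium trifluoromethanesulfonate | C[n+]1ccccc1-c1c(OCc2ccccc2)cc2c(c1OCc1ccccc1)C(=O)CC(c1ccc(OCc3ccccc3)cc1)O2.[O-]S(=O)(=O)C(F)(F)F
F10 | step 8 | (2R)-5,7-bis(benzyloxy)-2-[4-(benzyloxy)phenyl]-6-[(2R)-1-methylpiperidin-2-yl]-2,3-dihydro-4H-chromen-4-one | CN1CCCC[C@@H]1c1c(OCc2ccccc2)cc2c(c1OCc1ccccc1)C(=O)C[C@H](c1ccc(OCc3ccccc3)cc1)O2
F11 | step 6 | tert-butyl (2E)-3-[3,5-bis(benzyloxy)-4-(pyridin-2-yl)phenoxy]prop-2-enoate | CC(C)(C)OC(=O)/C=C/Oc1cc(OCc2ccccc2)c(-c2ccccn2)c(OCc2ccccc2)c1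
F12 | step 6 | (2E)-3-[3,5-bis(benzyloxy)-4-(pyridin-2-yl)phenoxy]prop-2-enoic acid | OC(=O)/C=C/Oc1cc(OCc2ccccc2)c(-c2ccccn2)c(OCc2ccccc2)c1
F0 | step 10 | none | none
A1 | alternative 1 | (2S)-5,7-dihydroxy-2-(4-hydroxyphenyl)-2,3-dihydro-4H-chromen-4-one ((2S)-naringenin) | O=C1C[C@@H](c2ccc(O)cc2)Oc2cc(O)cc(O)c12
A2 | alternative 1 | 1-methyl-2,3,4,5-tetrahydropyridin-1-ium | C[N+]1=CCCCC1
A3 | alternative 1 | (2S)-5,7-dihydroxy-2-(4-hydroxyphenyl)-8-(1-methylpiperidin-2-yl)-2,3-dihydro-4H-chromen-4-one (C2'' epimers) | CN1CCCCC1c1c(O)cc(O)c2c1O[C@H](c1ccc(O)cc1)CC2=O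
A4 | alternative 2 | chloro{(2S)-1-[(tert-butoxy)carbonyl]piperidin-2-yl}zinc | CC(C)(C)OC(=O)N1CCCC[C@@H]1[Zn]Cl
A5 | alternative 2 | [4-bromo-3,5-bis(benzyloxy)phenoxy]tri(propan-2-yl)silane | CC(C)[Si](Oc1cc(OCc2ccccc2)c(Br)c(OCc2ccccc2)c1)(C(C)C)C(C)C
A6 | alternative 2 | tert-butyl (2R)-2-{2,6-bis(benzyloxy)-4-[tri(propan-2-yl)silyloxy]phenyl}piperidine-1-carboxylate | CC(C)(C)OC(=O)N1CCCC[C@@H]1c1c(OCc2ccccc2)cc(O[Si](C(C)C)(C(C)C)C(C)C)cc1OCc1ccccc1
A7 | alternative 3 | (2R)-2-{2,6-bis(benzyloxy)-4-[tri(propan-2-yl)silyloxy]phenyl}cyclopentan-1-one | O=C1CCC[C@@H]1c1c(OCc2ccccc2)cc(O[Si](C(C)C)(C(C)C)C(C)C)cc1OCc1ccccc1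
A8 | alternative 3 | N-[(1E,2R)-2-{2,6-bis(benzyloxy)-4-[tri(propan-2-yl)silyloxy]phenyl}cyclopentylidene]hydroxylamine | O/N=C1\CCC[C@@H]1c1c(OCc2ccccc2)cc(O[Si](C(C)C)(C(C)C)C(C)C)cc1OCc1ccccc1
A9 | alternative 3 | (6R)-6-{2,6-bis(benzyloxy)-4-[tri(propan-2-yl)silyloxy]phenyl}piperidin-2-one | O=C1CCC[C@H](c2c(OCc3ccccc3)cc(O[Si](C(C)C)(C(C)C)C(C)C)cc2OCc2ccccc2)N1
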